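## The problem

Target **19** is 3-[2-(3-hydroxy-5-methoxyphenyl)ethyl]-2,4-bis(4-hydroxybenzyl)phenol. Its four benzene rings are held together only by sp3 links: a CH2CH2 bridge runs from ring A (the 3-hydroxy-5-methoxyphenyl ring) to C3 of the central phenol ring B, and single CH2 groups join C2 and C4 of ring B to the 4-hydroxyphenyl rings C and D. No ring is fused and there is no stereocentre, so nothing has to be set or relayed; the problem is purely positional. Ring B carries four contiguous substituents (OH at C1, benzyl at C2, the bridge at C3, benzyl at C4), the bridge carbon is flanked on both sides, and only C5 and C6 are unsubstituted. Late electrophilic benzylation of a bibenzyl cannot be trusted to give this pattern, because ring A is a resorcinol ether and more nucleophilic than ring B, and within ring B the open C6 would react before the pocket at C2. The four phenolic oxygens must end as three free hydroxyls and one methyl ether; the free phenols are oxidation-prone and the 4-hydroxybenzyl arenes can ionise to quinone methides in acid, so all phenols are best kept as ethers until the last step. The enabling feature is that C2 and C3 of ring B are neighbours and each bears a benzylic sp3 carbon (the CH2 leading to ring C and the first CH2 of the bridge). An oxygen joining these two carbons turns ring B into a 1,3-dihydroisobenzofuran whose two C–O bonds are benzylic and therefore removable by hydrogenolysis. That bicycle is the (2+2+2) adduct of a dipropargyl ether with an alkyne: C2 and C3 are the inner alkyne carbons, C1 (oxygen) and C4 (benzyl) are the diyne termini, and the unsubstituted C5–C6 pair is acetylene.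

## Retrosynthesis

**19 to 18.** No skeletal bond is cut. An oxygen is inserted between the two benzylic carbons on C2 and C3 of ring B, and the phenols of rings A, C and D are benzylated. This gives the dihydroisobenzofuranol **18**. All five benzylic C–O bonds of **18** fall to one hydrogenolysis, and the ring B phenol needs no protection because it is made in the step before. The forward reaction must cleave both ring C–O bonds, including the hindered secondary one, and thereby erase the two carbinol stereocentres.

**18 to 17.** The C1–O bond of ring B is traced to a C–B bond in arylboronate **17**. Boron is preferred to a protected oxygen as the placeholder because a boryl alkyne is a tolerated partner in cobalt cyclotrimerisation, whereas an ynol ether is not a comfortable one. The oxidation must only replace boron by oxygen at the same carbon.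

**17 to 15 and 16 (key disconnection).** Three bonds of ring B are cut: C2–C3, C4–C5 and C6–C1. This unravels both the benzene ring and the five-membered ether ring to the acyclic diyne boronate **15** and acetylene **16**. An untethered three-alkyne combination would raise a regiochemical question at every bond; here the ether tether pairs the two substituted alkynes and the third partner is symmetrical. The simplification is large: a tetrasubstituted benzene fused to a heterocycle becomes an open chain plus a two-carbon gas. The forward step must favour the cross reaction over diyne oligomerisation and acetylene self-trimerisation.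

**15 to 11 and 12.** The C(sp)–B bond is cut to the terminal diyne **11** and the borate ester **12**. Boron is introduced last before the cycloaddition because an alkynylboronate would not survive the acid of the ether-forming step. The forward reaction must remove the acetylenic proton without touching the activated ether C–H.

**11 to 8 and 10.** The ether C–O bond at the aryl-bearing carbinol carbon is cut, giving the propargylic alcohols **8** and **10**. This carbon is chosen because its cation is stabilised by the 4-benzyloxyphenyl group and the alkyne, so the bond can be made by acid-catalysed substitution. The other carbinol carbon cannot ionise, and SN2 displacement at either secondary propargylic centre would invite elimination. The cut divides the molecule into two halves of similar size. The forward step must deliver O-alkylation by **8** and not C-alkylation of its electron-rich ring A.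

**8 to 6 and 4; 10 to 9.** Each propargylic alcohol is opened at the carbinol–alkyne bond. **8** comes from the acetylide of arylpropyne **6** and arylacetaldehyde **4**; **10** comes from 4-(benzyloxy)benzaldehyde **9** and an ethynyl Grignard reagent. These are plain carbonyl additions. The only demand is that addition to the enolisable aldehyde **4** outruns its deprotonation.

**6 to 5; 4 to 3 to 2 to 1.** The sp–sp3 bond of **6** is cut to 4-(benzyloxy)benzyl chloride **5** and an ethynyl nucleophile. Aldehyde **4** is the one-carbon homologue of benzaldehyde **2**, reached through enol ether **3**. **2** is the benzyl ether of commercial 3-hydroxy-5-methoxybenzaldehyde **1**, which already holds the ring A oxygens in differentiated form.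

## Roads not taken

**Alternative 1:** The cut goes through ring A. In an Alder–Rickert sequence the cyclic diene 1-methoxy-3-(trimethylsilyloxy)cyclohexa-1,3-diene A2 adds thermally to the alkynoate benzyl 5-{3-(benzyloxy)-2,6-bis[4-(benzyloxy)benzyl]phenyl}pent-2-ynoate A3. The bicyclic adduct expels its two-carbon bridge and the silyl ether is hydrolysed, giving benzoate A1; hydrogenolysis and decarboxylation would finish.
- Merits: the polarised diene fixes the regiochemistry, and the methoxy and hydroxy groups of ring A are differentiated by construction, with no protecting group on that phenol.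
- Weak points: ring A in this oxidation pattern is purchasable as **1**. A3 already contains the finished ring B with all four contiguous substituents, so the hard part is pushed into a starting material that needs its own multistep synthesis. A β-alkyl ynoate is a sluggish dienophile needing high temperature, and a carboxyl carbon is carried only to be removed.
- Comparison: the ring A end game is cleaner than in the chosen route, which needs a benzyl group on ring A and a sensitive arylacetaldehyde. But it spends its key step on the ring that needs no synthesis, whereas the chosen plan spends it on ring B.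

**Alternative 2:** The cut removes both aryl–CH2 bonds and the aryl–bridge bond of ring B in one Catellani reaction. 1-(Benzyloxy)-3-iodobenzene A5, two equivalents of benzyl chloride **5** and 1-(benzyloxy)-3-methoxy-5-vinylbenzene A6 would react under Pd(OAc)2, tri(2-furyl)phosphine, norbornene and Cs2CO3 to give stilbene A4. One hydrogenation of A4 would saturate the alkene and remove all four benzyl groups.
- Merits: this is by far the shortest route, roughly four steps against eleven, fully convergent and with no ring construction. In step economy it is clearly better than the chosen plan.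
- Weak points: the two ortho positions of A5 are not equivalent, since one lies between iodine and the benzyloxy group. After the first benzylation at the open position the palladacycle already has an ortho substituent and can expel norbornene and terminate by Heck coupling, giving an under-benzylated stilbene. The second C–H palladation must occur in the hindered pocket. Benzylic chlorides also add oxidatively to zerovalent palladium and can benzylate the styrene or norbornene directly.
- Comparison: the chosen plan sets against the shorter route that every substituent position is fixed by the connectivity of an acyclic precursor, so no positional isomer or under-benzylated product can form. The price is about seven more steps.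

**Alternative 3:** The cut again goes through ring A. The diketo-dioxinone 6-(6-{3-(benzyloxy)-2,6-bis[4-(benzyloxy)benzyl]phenyl}-2,4-dioxohexyl)-2,2-dimethyl-4H-1,3-dioxin-4-one A8 would cyclise with Et3N by aldol attack and dehydration to the benzodioxinone A7. Methylation of the free hydroxyl, opening of the dioxinone, decarboxylation and debenzylation would follow.
- Merits: the aromatisation is mild (amine base, room temperature, no transition metal, no gas), and the two ring A oxygens emerge differentiated, one free and one masked in the dioxinone.
- Weak points: as in alternative 1, ring B is untouched. A8 must be assembled by acylation chemistry from a 3-arylpropanoic acid that already carries the complete ring B, and several steps after the key step are spent removing the carboxyl carbon.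
- Comparison: the key step is gentler and more predictable than a cobalt cycloaddition with acetylene. But the differentiation it achieves is already supplied by commercial **1**, and the contiguous substitution of ring B, which the chosen plan solves, is left open.

Key step: step 9

Assumption: **8** and **10** are racemic, and **11**, **13**, **14**, **15**, **17** and **18** are carried as mixtures of diastereomers, since both carbinol stereocentres become CH2 groups in step 11.

## Route

Step 1
Reactants: 1 3-hydroxy-5-methoxybenzaldehyde
Product: 2 3-(benzyloxy)-5-methoxybenzaldehyde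
Conditions: BnBr, K2CO3, DMF, rt
Reagents that add atoms: benzyl bromide, BrCc1ccccc1
Why: Williamson ether synthesis on a phenoxide; the aldehyde is inert to carbonate and the benzyl group is chosen to fall in the final hydrogenolysis.

Step 2
Reactants: 2 3-(benzyloxy)-5-methoxybenzaldehyde
Product: 3 1-(benzyloxy)-3-methoxy-5-(2-methoxyethenyl)benzene (E/Z mixture)
Conditions: Ph3P(CH2OMe)Cl, KOtBu, THF, 0 °C to rt
Reagents that add atoms: (methoxymethyl)triphenylphosphonium chloride, COC[P+](c1ccccc1)(c1ccccc1)c1ccccc1.[Cl-]
Why: Wittig methoxymethylenation of an aryl aldehyde; the alkene geometry is irrelevant because both isomers hydrolyse to the same aldehyde.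

Step 3
Reactants: 3 1-(benzyloxy)-3-methoxy-5-(2-methoxyethenyl)benzene
Product: 4 2-[3-(benzyloxy)-5-methoxyphenyl]acetaldehyde
Conditions: 2 M aq. HCl, THF, 50 °C; crude aldehyde used at once
Reagents that add atoms: water, O
Why: Acid-catalysed enol ether hydrolysis (C-protonation, hydration, loss of methanol); dilute acid leaves the aryl benzyl ether intact and immediate use avoids aldol self-condensation.

Step 4
Reactants: 5 4-(benzyloxy)benzyl chloride
Product: 6 1-(benzyloxy)-4-(prop-2-yn-1-yl)benzene
Conditions: HC≡CMgBr (2 equiv), CuCl (10 mol%), THF, 50 °C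
Reagents that add atoms: ethynylmagnesium bromide, C#C[Mg]Br
Why: Copper-catalysed cross-coupling of an alkynyl Grignard reagent with a benzylic chloride; excess Grignard reagent prevents a second benzylation of the product alkyne, and a short reaction time limits isomerisation to the allene.

Step 5
Reactants: 6 1-(benzyloxy)-4-(prop-2-yn-1-yl)benzene; 4 2-[3-(benzyloxy)-5-methoxyphenyl]acetaldehyde
Product: 8 rac-1-[3-(benzyloxy)-5-methoxyphenyl]-5-[4-(benzyloxy)phenyl]pent-3-yn-2-ol, via lithium 3-[4-(benzyloxy)phenyl]prop-1-yn-1-ide 7 (not isolated)
Conditions: 6 (1.3 equiv), n-BuLi, THF, −78 °C; then 4, −78 to −20 °C; then H2O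
Reagents that add atoms: none
Why: 1,2-Addition of a lithium acetylide to an aldehyde; the sp C–H is removed selectively at −78 °C, and low temperature with excess acetylide limits enolisation of the arylacetaldehyde. The carbinol centre forms racemic and is erased in step 11.

Step 6
Reactants: 9 4-(benzyloxy)benzaldehyde
Product: 10 rac-1-[4-(benzyloxy)phenyl]prop-2-yn-1-ol
Conditions: HC≡CMgBr, THF, 0 °C; then H2O
Reagents that add atoms: ethynylmagnesium bromide, C#C[Mg]Br
Why: Grignard addition of an acetylide to a non-enolisable aryl aldehyde; the racemic centre is erased in step 11.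

Step 7
Reactants: 8 rac-1-[3-(benzyloxy)-5-methoxyphenyl]-5-[4-(benzyloxy)phenyl]pent-3-yn-2-ol; 10 rac-1-[4-(benzyloxy)phenyl]prop-2-yn-1-ol
Product: 11 1-(benzyloxy)-3-[2-({1-[4-(benzyloxy)phenyl]prop-2-yn-1-yl}oxy)-5-[4-(benzyloxy)phenyl]pent-3-yn-1-yl]-5-methoxybenzene (mixture of diastereomers)
Conditions: FeCl3 (5 mol%), 4 Å MS, MeCN, 0 °C to rt; 10 (1.5 equiv) added slowly
Reagents that add atoms: none
Why: Lewis-acid-catalysed SN1 propargylic substitution (dehydrative etherification); FeCl3 ionises only 10, whose cation is stabilised by the 4-benzyloxyphenyl group and the alkyne, and the hydroxyl of 8 captures it. Alcohol 8 cannot ionise, any symmetrical ether of 10 re-enters through the same cation, and the uncontrolled new centre is harmless.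

Step 8
Reactants: 11 1-(benzyloxy)-3-[2-({1-[4-(benzyloxy)phenyl]prop-2-yn-1-yl}oxy)-5-[4-(benzyloxy)phenyl]pent-3-yn-1-yl]-5-methoxybenzene; 12 2-isopropoxy-4,4,5,5-tetramethyl-1,3,2-dioxaborolane
Product: 15 2-{3-[4-(benzyloxy)phenyl]-3-({1-[3-(benzyloxy)-5-methoxyphenyl]-5-[4-(benzyloxy)phenyl]pent-3-yn-2-yl}oxy)prop-1-yn-1-yl}-4,4,5,5-tetramethyl-1,3,2-dioxaborolane (mixture of diastereomers), via terminal lithium acetylide 13 (not isolated), via lithium alkynyl(isopropoxy)borate 14 (not isolated)
Conditions: n-BuLi (1.0 equiv), THF, −78 °C; 12, −78 °C; HCl in Et2O (1.0 equiv), −78 °C to rt; filtered and used crude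
Reagents that add atoms: none
Why: Deprotonation of the terminal alkyne, capture of the acetylide by the borate ester to an ate complex, and acid-induced loss of isopropoxide, the standard preparation of alkynyl pinacolboronates. One equivalent of base at −78 °C takes the acetylenic proton before the activated ether C–H, and anhydrous work-up protects the C(sp)–B bond.

Step 9
Reactants: 15 2-{3-[4-(benzyloxy)phenyl]-3-({1-[3-(benzyloxy)-5-methoxyphenyl]-5-[4-(benzyloxy)phenyl]pent-3-yn-2-yl}oxy)prop-1-yn-1-yl}-4,4,5,5-tetramethyl-1,3,2-dioxaborolane; 16 acetylene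
Product: 17 2-{7-[4-(benzyloxy)benzyl]-1-[3-(benzyloxy)-5-methoxybenzyl]-3-[4-(benzyloxy)phenyl]-1,3-dihydroisobenzofuran-4-yl}-4,4,5,5-tetramethyl-1,3,2-dioxaborolane (cis/trans mixture)
Conditions: CpCo(CO)2 (20 mol%), HC≡CH (1 atm, continuous purge), toluene, hν, 80 °C; 15 added by syringe pump
Reagents that add atoms: none
Why: This is a cobalt-mediated (2+2+2) alkyne cyclotrimerisation; the closest known reactions are CpCo cocyclisations of dipropargyl ethers with monoalkynes, which give 1,3-dihydroisobenzofurans, and of boryl-substituted alkynes, which give arylboronates. Loss of CO from CpCo(CO)2 under light lets monovalent cobalt bind both alkynes of 15, and oxidative coupling joins the two inner alkyne carbons to a bicyclic trivalent cobaltacyclopentadiene; this C–C bond closes the five-membered ether ring, whose size is dictated by the three-atom C–O–C tether. Acetylene 16 then coordinates and inserts, and reductive elimination forms the two bonds from the diyne termini to the acetylene carbons, closing benzene ring B and returning monovalent cobalt. No stereocentre is formed; the two carbinol centres are untouched, so 17 is a cis/trans mixture that converges in step 11. Regiochemistry is not at issue, because both substituted termini sit in the tethered diyne and acetylene is symmetrical, so boron must end at C4 and the benzyl group at C7. The selectivity needed is chemoselectivity for the cross reaction over oligomerisation of 15: both termini of 15 are substituted (Bpin, CH2Ar), which makes a second molecule of 15 a poor third alkyne, whereas unhindered acetylene is kept in large excess and 15 is kept dilute by slow addition. Self-trimerisation of acetylene gives only benzene, and the C–B bond, the benzyl ethers and the propargylic C–O bonds are inert to the neutral cobalt species.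

Step 10
Reactants: 17 2-{7-[4-(benzyloxy)benzyl]-1-[3-(benzyloxy)-5-methoxybenzyl]-3-[4-(benzyloxy)phenyl]-1,3-dihydroisobenzofuran-4-yl}-4,4,5,5-tetramethyl-1,3,2-dioxaborolane
Product: 18 7-[4-(benzyloxy)benzyl]-1-[3-(benzyloxy)-5-methoxybenzyl]-3-[4-(benzyloxy)phenyl]-1,3-dihydroisobenzofuran-4-ol (cis/trans mixture)
Conditions: NaBO3·4H2O, THF/H2O (1:1), rt
Reagents that add atoms: sodium perborate (used as the tetrahydrate), [Na+].[O-]B1OO1
Why: Oxidation of an arylboronic ester by perborate: peroxide adds to boron, the aryl group migrates from boron to oxygen at the same carbon, and hydrolysis frees the phenol. Benzyl ethers and the cyclic ether are inert to this mild nucleophilic oxidant.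

Step 11
Reactants: 18 7-[4-(benzyloxy)benzyl]-1-[3-(benzyloxy)-5-methoxybenzyl]-3-[4-(benzyloxy)phenyl]-1,3-dihydroisobenzofuran-4-ol
Product: 19 3-[2-(3-hydroxy-5-methoxyphenyl)ethyl]-2,4-bis(4-hydroxybenzyl)phenol
Conditions: H2 (3 atm), Pd(OH)2/C, EtOAc/AcOH, 40 °C
Reagents that add atoms: none
Why: Palladium-catalysed hydrogenolysis of benzylic C–O bonds: the benzhydrylic ring C–O bond cleaves first, and the resulting secondary benzylic alcohol and the three aryl benzyl ethers follow under the mildly acidic conditions. Both carbinol centres become CH2 groups, so the diastereomers converge on the achiral target; the methyl ether is untouched.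

## Compound list

1 | 3-hydroxy-5-methoxybenzaldehyde | COc1cc(O)cc(C=O)c1 | starting material
2 | 3-(benzyloxy)-5-methoxybenzaldehyde | COc1cc(OCc2ccccc2)cc(C=O)c1 | intermediate
3 | 1-(benzyloxy)-3-methoxy-5-(2-methoxyethenyl)benzene (E/Z mixture) | COC=Cc1cc(OC)cc(OCc2ccccc2)c1 | intermediate
4 | 2-[3-(benzyloxy)-5-methoxyphenyl]acetaldehyde | COc1cc(OCc2ccccc2)cc(CC=O)c1 | intermediate
5 | 4-(benzyloxy)benzyl chloride | ClCc1ccc(OCc2ccccc2)cc1 | starting material
6 | 1-(benzyloxy)-4-(prop-2-yn-1-yl)benzene | C#CCc1ccc(OCc2ccccc2)cc1 | intermediate
7 | lithium 3-[4-(benzyloxy)phenyl]prop-1-yn-1-ide | [Li]C#CCc1ccc(OCc2ccccc2)cc1 | intermediate (not isolated)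
8 | rac-1-[3-(benzyloxy)-5-methoxyphenyl]-5-[4-(benzyloxy)phenyl]pent-3-yn-2-ol | OC(Cc1cc(OC)cc(OCc2ccccc2)c1)C#CCc1ccc(OCc2ccccc2)cc1 | intermediate
9 | 4-(benzyloxy)benzaldehyde | O=Cc1ccc(OCc2ccccc2)cc1 | starting material
10 | rac-1-[4-(benzyloxy)phenyl]prop-2-yn-1-ol | C#CC(O)c1ccc(OCc2ccccc2)cc1 | intermediate
11 | 1-(benzyloxy)-3-[2-({1-[4-(benzyloxy)phenyl]prop-2-yn-1-yl}oxy)-5-[4-(benzyloxy)phenyl]pent-3-yn-1-yl]-5-methoxybenzene (mixture of diastereomers) | C#CC(OC(Cc1cc(OC)cc(OCc2ccccc2)c1)C#CCc1ccc(OCc2ccccc2)cc1)c1ccc(OCc2ccccc2)cc1 | intermediate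
12 | 2-isopropoxy-4,4,5,5-tetramethyl-1,3,2-dioxaborolane | CC(C)OB1OC(C)(C)C(C)(C)O1 | starting material
13 | terminal lithium acetylide of 11 (mixture of diastereomers) | [Li]C#CC(OC(Cc1cc(OC)cc(OCc2ccccc2)c1)C#CCc1ccc(OCc2ccccc2)cc1)c1ccc(OCc2ccccc2)cc1 | intermediate (not isolated)
14 | lithium alkynyl(isopropoxy)(pinacolato)borate formed from 13 and 12 (mixture of diastereomers) | [Li+].CC(C)O[B-]1(OC(C)(C)C(C)(C)O1)C#CC(OC(Cc1cc(OC)cc(OCc2ccccc2)c1)C#CCc1ccc(OCc2ccccc2)cc1)c1ccc(OCc2ccccc2)cc1 | intermediate (not isolated)
15 | 2-{3-[4-(benzyloxy)phenyl]-3-({1-[3-(benzyloxy)-5-methoxyphenyl]-5-[4-(benzyloxy)phenyl]pent-3-yn-2-yl}oxy)prop-1-yn-1-yl}-4,4,5,5-tetramethyl-1,3,2-dioxaborolane (mixture of diastereomers) | CC1(C)OB(C#CC(OC(Cc2cc(OC)cc(OCc3ccccc3)c2)C#CCc2ccc(OCc3ccccc3)cc2)c2ccc(OCc3ccccc3)cc2)OC1(C)C | intermediate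
16 | acetylene | C#C | starting material
17 | 2-{7-[4-(benzyloxy)benzyl]-1-[3-(benzyloxy)-5-methoxybenzyl]-3-[4-(benzyloxy)phenyl]-1,3-dihydroisobenzofuran-4-yl}-4,4,5,5-tetramethyl-1,3,2-dioxaborolane (cis/trans mixture) | CC1(C)OB(c2ccc(Cc3ccc(OCc4ccccc4)cc3)c3c2C(c2ccc(OCc4ccccc4)cc2)OC3Cc2cc(OC)cc(OCc3ccccc3)c2)OC1(C)C | intermediate
18 | 7-[4-(benzyloxy)benzyl]-1-[3-(benzyloxy)-5-methoxybenzyl]-3-[4-(benzyloxy)phenyl]-1,3-dihydroisobenzofuran-4-ol (cis/trans mixture) | Oc1ccc(Cc2ccc(OCc3ccccc3)cc2)c2c1C(c1ccc(OCc3ccccc3)cc1)OC2Cc1cc(OC)cc(OCc2ccccc2)c1 | intermediate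
19 | 3-[2-(3-hydroxy-5-methoxyphenyl)ethyl]-2,4-bis(4-hydroxybenzyl)phenol (achiral) | COc1cc(O)cc(CCc2c(Cc3ccc(O)cc3)ccc(O)c2Cc2ccc(O)cc2)c1 | target

## Step count and risk

Total steps: 11. Longest linear sequence: 9 steps (steps 1, 2, 3, 5, 7, 8, 9, 10, 11, from **1**).

**Step 9 (key step).**
- Risk: the cross-cyclotrimerisation may lose to oligomerisation of the diyne or to acetylene self-trimerisation, because little acetylene stays dissolved at the temperature the cobalt carbonyl needs. Cobalt may also be trapped as an unreactive cyclobutadiene or diene complex, and some boron may be lost by protodeboronation.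
- Fallback: replace gaseous acetylene by vinyl acetate as a liquid acetylene equivalent under cationic monovalent rhodium ([Rh(cod)2]BF4/BINAP, 1,2-dichloroethane, rt to 60 °C). Setting out from **15**, the diyne–alkene (2+2+2) cycloaddition would give the acetoxycyclohexadiene 7-[4-(benzyloxy)benzyl]-1-[3-(benzyloxy)-5-methoxybenzyl]-3-[4-(benzyloxy)phenyl]-4-(4,4,5,5-tetramethyl-1,3,2-dioxaborolan-2-yl)-1,3,5,6-tetrahydroisobenzofuran-6-yl acetate F1 (either regioisomer serves). This aromatises by loss of acetic acid and comes back to the route at **17**.

**Step 7.**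
- Risk: the stabilised propargylic cation from **10** may be diverted before the hindered secondary hydroxyl of **8** captures it. The diversions are Friedel–Crafts alkylation of the electron-rich ring A, self-etherification of **10**, and Meyer–Schuster rearrangement.
- Fallback: make the same C–O bond by carbene O–H insertion, which involves no cation. Setting out from **8**, Rh2(OAc)4-catalysed decomposition of methyl 2-[4-(benzyloxy)phenyl]-2-diazoacetate F2 would give the α-alkoxy ester methyl 2-({1-[3-(benzyloxy)-5-methoxyphenyl]-5-[4-(benzyloxy)phenyl]pent-3-yn-2-yl}oxy)-2-[4-(benzyloxy)phenyl]acetate F3. F2 is made by diazo transfer with 4-acetamidobenzenesulfonyl azide and DBU onto commercial methyl [4-(benzyloxy)phenyl]acetate. Reduction with i-Bu2AlH at −78 °C would give the aldehyde 2-({1-[3-(benzyloxy)-5-methoxyphenyl]-5-[4-(benzyloxy)phenyl]pent-3-yn-2-yl}oxy)-2-[4-(benzyloxy)phenyl]acetaldehyde F4. Ohira–Bestmann homologation (dimethyl (1-diazo-2-oxopropyl)phosphonate, K2CO3, MeOH) then comes back to the route at **11**.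

**Step 8.**
- Risk: deprotonation may compete at the doubly activated ether C–H (benzylic, propargylic and α to oxygen) and lead to Wittig rearrangement, and the C(sp)–B bond may hydrolyse during isolation.
- Fallback: base-free catalytic dehydrogenative C–H borylation of the terminal alkyne with pinacolborane, using a monovalent copper triflate carbene complex, (CAAC)CuOTf, with catalytic Et3N. It sets out from **11**, involves no carbanion, releases only hydrogen and comes back directly at **15**; no new compound arises.

**Step 11.**
- Risk: hydrogenolysis may stall after the easy benzhydrylic cleavage, leaving the hindered secondary benzylic C–O bond at the bridge carbon intact, or the electron-rich rings may be partly saturated if conditions are forced.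
- Fallback: separate the two tasks. Setting out from **18**, ionic hydrogenation (Et3SiH, BF3·OEt2, CH2Cl2, −40 to 0 °C) would reduce both ring C–O bonds through benzylic cations and give 3-{2-[3-(benzyloxy)-5-methoxyphenyl]ethyl}-2,4-bis[4-(benzyloxy)benzyl]phenol F5. Neutral hydrogenolysis of the three benzyl ethers (H2, Pd/C, EtOAc/EtOH, rt) then comes back to the route at **19**.

## Further compounds

F1 | step 9 | 7-[4-(benzyloxy)benzyl]-1-[3-(benzyloxy)-5-methoxybenzyl]-3-[4-(benzyloxy)phenyl]-4-(4,4,5,5-tetramethyl-1,3,2-dioxaborolan-2-yl)-1,3,5,6-tetrahydroisobenzofuran-6-yl acetate (isomer mixture, one regioisomer drawn) | CC(=O)OC1CC(B2OC(C)(C)C(C)(C)O2)=C2C(c3ccc(OCc4ccccc4)cc3)OC(Cc3cc(OC)cc(OCc4ccccc4)c3)C2=C1Cc1ccc(OCc2ccccc2)cc1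
F2 | step 7 | methyl 2-[4-(benzyloxy)phenyl]-2-diazoacetate | COC(=O)C(=[N+]=[N-])c1ccc(OCc2ccccc2)cc1
F3 | step 7 | methyl 2-({1-[3-(benzyloxy)-5-methoxyphenyl]-5-[4-(benzyloxy)phenyl]pent-3-yn-2-yl}oxy)-2-[4-(benzyloxy)phenyl]acetate (mixture of diastereomers) | COC(=O)C(OC(Cc1cc(OC)cc(OCc2ccccc2)c1)C#CCc1ccc(OCc2ccccc2)cc1)c1ccc(OCc2ccccc2)cc1
F4 | step 7 | 2-({1-[3-(benzyloxy)-5-methoxyphenyl]-5-[4-(benzyloxy)phenyl]pent-3-yn-2-yl}oxy)-2-[4-(benzyloxy)phenyl]acetaldehyde (mixture of diastereomers) | O=CC(OC(Cc1cc(OC)cc(OCc2ccccc2)c1)C#CCc1ccc(OCc2ccccc2)cc1)c1ccc(OCc2ccccc2)cc1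
F0 | step 8 | none | none
F5 | step 11 | 3-{2-[3-(benzyloxy)-5-methoxyphenyl]ethyl}-2,4-bis[4-(benzyloxy)benzyl]phenol | COc1cc(OCc2ccccc2)cc(CCc2c(Cc3ccc(OCc4ccccc4)cc3)ccc(O)c2Cc2ccc(OCc3ccccc3)cc2)c1
A1 | alternative 1 | benzyl 2-{2-[3-(benzyloxy)-2,6-bis[4-(benzyloxy)benzyl]phenyl]ethyl}-4-hydroxy-6-methoxybenzoate | COc1cc(O)cc(CCc2c(Cc3ccc(OCc4ccccc4)cc3)ccc(OCc3ccccc3)c2Cc2ccc(OCc3ccccc3)cc2)c1C(=O)OCc1ccccc1
A2 | alternative 1 | 1-methoxy-3-(trimethylsilyloxy)cyclohexa-1,3-diene | COC1=CC(O[Si](C)(C)C)=CCC1
A3 | alternative 1 | benzyl 5-{3-(benzyloxy)-2,6-bis[4-(benzyloxy)benzyl]phenyl}pent-2-ynoate | O=C(OCc1ccccc1)C#CCCc1c(Cc2ccc(OCc3ccccc3)cc2)ccc(OCc2ccccc2)c1Cc1ccc(OCc2ccccc2)cc1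
A4 | alternative 2 | 1-(benzyloxy)-3-[(E)-2-{3-(benzyloxy)-2,6-bis[4-(benzyloxy)benzyl]phenyl}ethenyl]-5-methoxybenzene | COc1cc(OCc2ccccc2)cc(/C=C/c2c(Cc3ccc(OCc4ccccc4)cc3)ccc(OCc3ccccc3)c2Cc2ccc(OCc3ccccc3)cc2)c1
A5 | alternative 2 | 1-(benzyloxy)-3-iodobenzene | Ic1cccc(OCc2ccccc2)c1
A6 | alternative 2 | 1-(benzyloxy)-3-methoxy-5-vinylbenzene | C=Cc1cc(OC)cc(OCc2ccccc2)c1
A7 | alternative 3 | 5-{2-[3-(benzyloxy)-2,6-bis[4-(benzyloxy)benzyl]phenyl]ethyl}-7-hydroxy-2,2-dimethyl-4H-benzo[d][1,3]dioxin-4-one | CC1(C)OC(=O)c2c(CCc3c(Cc4ccc(OCc5ccccc5)cc4)ccc(OCc4ccccc4)c3Cc3ccc(OCc4ccccc4)cc3)cc(O)cc2O1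
A8 | alternative 3 | 6-(6-{3-(benzyloxy)-2,6-bis[4-(benzyloxy)benzyl]phenyl}-2,4-dioxohexyl)-2,2-dimethyl-4H-1,3-dioxin-4-one | CC1(C)OC(CC(=O)CC(=O)CCc2c(Cc3ccc(OCc4ccccc4)cc3)ccc(OCc3ccccc3)c2Cc2ccc(OCc3ccccc3)cc2)=CC(=O)O1
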